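Retrosynthetic overview (germacrane numbering; ring A = cyclodecane C1–C10, ring B = butenolide O–C6–C7=C11–C12, ring C = oxirane C4–C5)
1. Feature: in ring A the C1 ketone lies between the C2 methylene and the fully substituted C10. C1 is therefore removed as carbon monoxide and C10 is carried as an sp2 carbon (C10=C14).
2. Endgame (C–O bonds only): 8-O-tiglate, 10-O- and 13-O-acetates, C10–OH and the C14 methyl by hydrogen-atom-transfer hydration of the 10(14)-methylene enone, ring C from the E-C4=C5 alkene.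
3. Key disconnection: C1–C2 and C1–C10 together. A C2 alkylborane (from the terminal alkene of the C2–C5 diene), CO and a C10 alkenyl bromide close ring A.
4. Precursor: C8–C9 by asymmetric 2-bromoallylboration of a 4-formylbutenolide. Ring B and its tetrasubstituted C7=C11 alkene come from syn-carbocupration of a γ-silyloxy ynoate (C7–C8), trapping at C11 (C11–C13) and lactonisation. C6–C7 comes from asymmetric alkynylation of (E)-3-methylpenta-2,4-dienal.
5. Ring order: ring B (step 7), ring A (step 14), ring C (step 15).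

Key step: step 14

Assumption: the (S,S) antipodes of ProPhenol and of the ditosyl-diphenylethylenediamine boron controller are taken to be those that attack the Si faces named in steps 3 and 12; if the sense of either is the reverse, its mirror image is used and nothing else changes.

Step 1
Reactants: 1 (E)-3-methylpent-2-en-4-yn-1-ol
Product: 2 (E)-3-methylpenta-2,4-dien-1-ol
Conditions: H2 (1 atm, 1 equiv), Pd/CaCO3–Pb(OAc)2, quinoline, EtOAc, 0–23 °C
Reagents that add atoms: none
Why: Lindlar-type semihydrogenation: the lead- and quinoline-poisoned palladium surface binds the terminal alkyne much more strongly than the diene that is formed, so uptake should stop after one equivalent and the E-C4=C5 alkene is kept.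

Step 2
Reactants: 2 (E)-3-methylpenta-2,4-dien-1-ol
Product: 3 (E)-3-methylpenta-2,4-dienal
Conditions: MnO2 (excess), CH2Cl2, 23 °C
Reagents that add atoms: none
Why: Heterogeneous MnO2 oxidation is selective for allylic alcohols, is neutral and should leave the E-geometry and the volatile dienal (used as its solution) intact.

Step 3
Reactants: 3 (E)-3-methylpenta-2,4-dienal; 4 methyl propiolate
Product: 5 methyl (4R,5E)-4-hydroxy-6-methylocta-5,7-dien-2-ynoate
Conditions: (S,S)-ProPhenol (10 mol %), ZnMe2 (3 equiv), toluene, 4 °C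
Reagents that add atoms: none
Why: ProPhenol/zinc-catalysed asymmetric alkynylation, a reaction class established for enals with methyl propiolate, in which the dinuclear zinc pocket binds aldehyde and zinc acetylide together and directs attack to the Si face of 3, setting C6 (4R in 5).

Step 4
Reactants: 5 methyl (4R,5E)-4-hydroxy-6-methylocta-5,7-dien-2-ynoate
Product: 6 methyl (4R,5E)-6-methyl-4-(triethylsilyloxy)octa-5,7-dien-2-ynoate
Conditions: Et3SiCl, imidazole, CH2Cl2, 0 °C
Reagents that add atoms: chlorotriethylsilane, CC[Si](Cl)(CC)CC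
Why: Routine silyl ether formation that keeps the C6 oxygen from quenching the cuprate and from lactonising before C11 is substituted; a triethylsilyl group is chosen because dilute acid removes it later.

Step 5
Reactants: 7 4-methoxybenzyl alcohol; 8 tributyl(iodomethyl)stannane
Product: 9 tributyl[(4-methoxybenzyloxy)methyl]stannane
Conditions: NaH, THF/DMF, 0→23 °C
Reagents that add atoms: none
Why: Williamson ether synthesis: the alkoxide of 7 displaces the primary iodide next to tin by SN2 and gives the tin precursor of a hydroxymethyl-anion equivalent for C8.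

Step 6
Reactants: 6 methyl (4R,5E)-6-methyl-4-(triethylsilyloxy)octa-5,7-dien-2-ynoate; 9 tributyl[(4-methoxybenzyloxy)methyl]stannane
Product: 12 methyl (2Z,4R,5E)-3-[(4-methoxybenzyloxy)methyl]-6-methyl-2-[(pinacolatoboryl)methyl]-4-(triethylsilyloxy)octa-2,5,7-trienoate, via lithium bis(alkoxymethyl)cuprate 10 (not isolated), via C11 alkenylcuprate 11 (not isolated)
Conditions: 9 (2.2 equiv), n-BuLi, THF, −78 °C; CuBr·SMe2 (1.1 equiv), −78→−50 °C; 6, −78 °C; HMPA, ICH2Bpin, −78→0 °C; aqueous work-up
Reagents that add atoms: 2-(iodomethyl)-4,4,5,5-tetramethyl-1,3,2-dioxaborolane, ICB1OC(C)(C)C(C)(C)O1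
Why: Tin–lithium exchange and cuprate formation give 10, whose syn-carbocupration of the alkynoate puts the C8 unit on the β-carbon C7 and copper on C11 (11), and HMPA-assisted alkylation of this configurationally stable alkenylcopper by the iodomethylboronate proceeds with retention (the known carbocupration–trapping route to tetrasubstituted 2-alkoxycarbonyl allylboronates), so that C6 and C12 end up cis on the C7=C11 alkene.

Step 7
Reactants: 12 methyl (2Z,4R,5E)-3-[(4-methoxybenzyloxy)methyl]-6-methyl-2-[(pinacolatoboryl)methyl]-4-(triethylsilyloxy)octa-2,5,7-trienoate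
Product: 14 (5R)-3-(hydroxymethyl)-4-[(4-methoxybenzyloxy)methyl]-5-[(1E)-2-methylbuta-1,3-dienyl]furan-2(5H)-one, via C13 allylic alcohol ester 13 (not isolated)
Conditions: 30% H2O2, NaHCO3, THF/H2O, 0 °C; then 1 M HCl, THF, 23 °C
Reagents that add atoms: hydrogen peroxide, OO
Why: Peroxide oxidation of the allylic C–B bond occurs by 1,2-migration without allylic shift to give C13–OH (13), and dilute acid then cleaves the labile C6 silyl ether so that the Z-γ-hydroxy enoate lactonises to ring B by 5-exo-trig acyl substitution without touching the C6 stereocentre.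

Step 8
Reactants: 14 (5R)-3-(hydroxymethyl)-4-[(4-methoxybenzyloxy)methyl]-5-[(1E)-2-methylbuta-1,3-dienyl]furan-2(5H)-one
Product: 15 (5R)-4-[(4-methoxybenzyloxy)methyl]-5-[(1E)-2-methylbuta-1,3-dienyl]-3-[(triethylsilyloxy)methyl]furan-2(5H)-one
Conditions: Et3SiCl, imidazole, CH2Cl2, 0 °C
Reagents that add atoms: chlorotriethylsilane, CC[Si](Cl)(CC)CC
Why: Routine silylation of the primary C13 alcohol; the silyl ether is inert to palladium and phosphate in step 14 and can later be removed beside the C8 silyl ether.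

Step 9
Reactants: 15 (5R)-4-[(4-methoxybenzyloxy)methyl]-5-[(1E)-2-methylbuta-1,3-dienyl]-3-[(triethylsilyloxy)methyl]furan-2(5H)-one
Product: 16 (5R)-4-(hydroxymethyl)-5-[(1E)-2-methylbuta-1,3-dienyl]-3-[(triethylsilyloxy)methyl]furan-2(5H)-one
Conditions: DDQ, CH2Cl2/pH 7 buffer, 0 °C
Reagents that add atoms: none
Why: Oxidative cleavage of the 4-methoxybenzyl ether by DDQ (electron transfer, then hydrolysis of the oxocarbenium ion) is orthogonal to the silyl ether, and buffered cold conditions limit attack on the diene and lactone migration to the freed C8 hydroxyl.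

Step 10
Reactants: 16 (5R)-4-(hydroxymethyl)-5-[(1E)-2-methylbuta-1,3-dienyl]-3-[(triethylsilyloxy)methyl]furan-2(5H)-one
Product: 17 (2R)-2-[(1E)-2-methylbuta-1,3-dienyl]-5-oxo-4-[(triethylsilyloxy)methyl]-2,5-dihydrofuran-3-carbaldehyde
Conditions: Dess–Martin periodinane, NaHCO3, CH2Cl2, 0→23 °C
Reagents that add atoms: none
Why: Dess–Martin oxidation is neutral and fast, which matters because the C6–H of the 4-formylbutenolide is doubly activated and would epimerise under basic oxidation conditions.

Step 11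
Reactants: 18 2,3-dibromopropene
Product: 19 (2-bromoallyl)tributylstannane
Conditions: Bu3SnH, LDA, THF, 0 °C; CuBr·SMe2, −78 °C; 18, −78→0 °C
Reagents that add atoms: tributylstannane, CCCC[SnH](CCCC)CCCC
Why: Allylic substitution of the reactive allylic bromide by a stannylcopper nucleophile (SN2 and SN2′ give the same product), while the alkenyl bromide is inert at low temperature.

Step 12
Reactants: 17 (2R)-2-[(1E)-2-methylbuta-1,3-dienyl]-5-oxo-4-[(triethylsilyloxy)methyl]-2,5-dihydrofuran-3-carbaldehyde; 19 (2-bromoallyl)tributylstannane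
Product: 21 (5R)-4-[(1S)-3-bromo-1-hydroxybut-3-enyl]-5-[(1E)-2-methylbuta-1,3-dienyl]-3-[(triethylsilyloxy)methyl]furan-2(5H)-one, via B-(2-bromoallyl)diazaborolidine 20 (not isolated)
Conditions: (S,S)-TsNHCH(Ph)CH(Ph)NHTs, BBr3, CH2Cl2, 0→23 °C, evaporate; 19, CH2Cl2, 23 °C; 17, −78 °C; pH 7 buffer
Reagents that add atoms: none
Why: Tin-to-boron exchange gives the chiral allylborane 20, which adds through a closed chair transition state (asymmetric allylboration with a C2-symmetric diazaborolidine controller, documented for 2-haloallyl groups), the controller directing the 2-bromoallyl group to the Si face of the aldehyde and setting C8 as S under reagent control, with no base or oxidative work-up.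

Step 13
Reactants: 21 (5R)-4-[(1S)-3-bromo-1-hydroxybut-3-enyl]-5-[(1E)-2-methylbuta-1,3-dienyl]-3-[(triethylsilyloxy)methyl]furan-2(5H)-one
Product: 22 (5R)-4-[(1S)-3-bromo-1-(tert-butyldimethylsilyloxy)but-3-enyl]-5-[(1E)-2-methylbuta-1,3-dienyl]-3-[(triethylsilyloxy)methyl]furan-2(5H)-one
Conditions: TBSCl, imidazole, DMF, 23 °C
Reagents that add atoms: tert-butylchlorodimethylsilane, CC(C)(C)[Si](C)(C)Cl
Why: Silylation with the chloride and imidazole rather than the triflate and an amine avoids conversion of the butenolide into a 2-silyloxyfuran, which would erase C6, and blocks the C8 hydroxyl against lactone migration.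

Step 14
Reactants: 22 (5R)-4-[(1S)-3-bromo-1-(tert-butyldimethylsilyloxy)but-3-enyl]-5-[(1E)-2-methylbuta-1,3-dienyl]-3-[(triethylsilyloxy)methyl]furan-2(5H)-one; 23 carbon monoxide
Product: 25 (4E,6R,8S)-8-(tert-butyldimethylsilyloxy)-1-oxo-13-(triethylsilyloxy)germacra-4,7(11),10(14)-trien-12,6-olide, via C2 B-alkyl-9-BBN 24 (not isolated)
Conditions: 9-BBN-H (1.1 equiv), THF, 0→23 °C; then syringe-pump addition over 12 h to PdCl2(dppf) (20 mol %), powdered K3PO4 (3 equiv), CO (3 bar), 1,4-dioxane/THF, 50 °C, final concentration 1 mM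
Reagents that add atoms: none
Why: Proposed new method: 9-BBN adds to the only monosubstituted alkene (C2=C3) with boron on C2 to give 24; zerovalent palladium then inserts into the C10–Br bond, CO inserts to give the 2-substituted acryloylpalladium (C1–C10), phosphate-assisted B-alkyl transmetallation brings C2 onto palladium and reductive elimination forms C1–C2. The closest known reactions are the intermolecular carbonylative Suzuki–Miyaura coupling of 9-alkyl-9-BBN reagents with haloalkenes to enones, B-alkyl Suzuki–Miyaura macrocyclisation and carbonylative Stille macrocyclisation; their combination in a ten-membered ring has not been shown. Ring A closes at the transmetallation stage as an eleven-membered acyl(alkyl)palladacycle, which contracts to the ten-membered ketone on reductive elimination, and slow addition of 24 keeps the process intramolecular. No stereocentre is formed; C6, C8 and the E-C4=C5 geometry are spectators, and powdered K3PO4 in a non-aqueous medium is chosen to spare the acidic C6–H and to keep hydroxide away from the acylpalladium. Hydroboration selectivity rests on substitution and electronics (C4=C5 trisubstituted, C10=C14 deactivated by bromine, C7=C11 tetrasubstituted and electron-poor), and CO insertion outruns the slow B-alkyl transfer under CO pressure while direct coupling would need a strained nine-membered ring. The C13 oxygen is carried as a silyl ether because a 13-acetate is an allylic acetate of the Baylis–Hillman type that zerovalent palladium or the base could ionise or cleave.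

Step 15
Reactants: 25 (4E,6R,8S)-8-(tert-butyldimethylsilyloxy)-1-oxo-13-(triethylsilyloxy)germacra-4,7(11),10(14)-trien-12,6-olide
Product: 26 (4R,5R,6S,8S)-8-(tert-butyldimethylsilyloxy)-4,5-epoxy-1-oxo-13-(triethylsilyloxy)germacra-7(11),10(14)-dien-12,6-olide
Conditions: mCPBA, NaHCO3, CH2Cl2, −20→0 °C
Reagents that add atoms: 3-chloroperbenzoic acid, O=C(OO)c1cccc(Cl)c1
Why: Prilezhaev epoxidation picks the only electron-rich alkene (the enone and butenolide alkenes are deactivated) and should attack the exposed outer face of the E-cyclodecene, whose orientation is fixed by allylic strain between C15 and the C6 substituents, to give the trans-epoxide with 4R,5R configuration as in related germacran-6,12-olides.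

Step 16
Reactants: 26 (4R,5R,6S,8S)-8-(tert-butyldimethylsilyloxy)-4,5-epoxy-1-oxo-13-(triethylsilyloxy)germacra-7(11),10(14)-dien-12,6-olide
Product: 28 (4R,5R,6S,8S,10R)-8-(tert-butyldimethylsilyloxy)-4,5-epoxy-10-hydroxy-1-oxo-13-(triethylsilyloxy)germacr-7(11)-en-12,6-olide, via C10 hydroperoxide 27 (not isolated)
Conditions: Mn(dpm)3 (15 mol %), PhSiH3, O2 (1 atm), iPrOH/CH2Cl2, 0 °C; then P(OEt)3
Reagents that add atoms: dioxygen, O=O
Why: Mukaiyama-type hydrogen-atom-transfer hydration: the manganese hydride formed from Mn(dpm)3 and PhSiH3 delivers H to the terminal C14, the tertiary C10 radical conjugated with the C1 carbonyl captures O2 on the outer face of ring A (expected to give 10R, syn to the C8 oxygen), and the phosphite reduces hydroperoxide 27, while the tetrasubstituted butenolide alkene is too hindered to react.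

Step 17
Reactants: 28 (4R,5R,6S,8S,10R)-8-(tert-butyldimethylsilyloxy)-4,5-epoxy-10-hydroxy-1-oxo-13-(triethylsilyloxy)germacr-7(11)-en-12,6-olide
Product: 29 (4R,5R,6S,8S,10R)-8-(tert-butyldimethylsilyloxy)-4,5-epoxy-10,13-dihydroxy-1-oxogermacr-7(11)-en-12,6-olide
Conditions: PPTS (cat.), MeOH/CH2Cl2, 0 °C
Reagents that add atoms: none
Why: Acid-catalysed methanolysis distinguishes the primary triethylsilyl ether from the hindered secondary tert-butyldimethylsilyl ether by a wide rate margin and is mild enough for the epoxide.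

Step 18
Reactants: 29 (4R,5R,6S,8S,10R)-8-(tert-butyldimethylsilyloxy)-4,5-epoxy-10,13-dihydroxy-1-oxogermacr-7(11)-en-12,6-olide
Product: 30 (4R,5R,6S,8S,10R)-10,13-diacetoxy-8-(tert-butyldimethylsilyloxy)-4,5-epoxy-1-oxogermacr-7(11)-en-12,6-olide
Conditions: Ac2O, DMAP, Et3N, CH2Cl2, 23→35 °C
Reagents that add atoms: acetic anhydride, CC(=O)OC(C)=O
Why: DMAP-catalysed acylation esterifies the primary C13 and the tertiary C10 hydroxyl in one operation, the tertiary α-ketol needing the longer time, while C8 stays silylated.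

Step 19
Reactants: 30 (4R,5R,6S,8S,10R)-10,13-diacetoxy-8-(tert-butyldimethylsilyloxy)-4,5-epoxy-1-oxogermacr-7(11)-en-12,6-olide
Product: 31 (4R,5R,6S,8S,10R)-10,13-diacetoxy-4,5-epoxy-8-hydroxy-1-oxogermacr-7(11)-en-12,6-olide
Conditions: HF·pyridine, pyridine, THF, 0→23 °C
Reagents that add atoms: none
Why: Fluoride-driven desilylation under buffered, slightly acidic conditions avoids the alkoxide that could migrate the lactone (6,12 to 8,12) or shift the acetates.

Step 20
Reactants: 31 (4R,5R,6S,8S,10R)-10,13-diacetoxy-4,5-epoxy-8-hydroxy-1-oxogermacr-7(11)-en-12,6-olide; 32 tiglic acid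
Product: 34 CNP0175424.1 (4R,5R,6S,8S,10R)-10,13-diacetoxy-4,5-epoxy-1-oxo-8-tigloyloxygermacr-7(11)-en-12,6-olide, via tigloyl trichlorobenzoyl anhydride 33 (not isolated)
Conditions: 32, 2,4,6-trichlorobenzoyl chloride, Et3N, toluene, 23 °C; then 31, DMAP, 23 °C
Reagents that add atoms: none
Why: Yamaguchi esterification through mixed anhydride 33 acylates the hindered secondary C8 alcohol with retention at C8, and the thermodynamically preferred E-geometry of the tiglate is not at risk.

Compound list
1 | (E)-3-methylpent-2-en-4-yn-1-ol | C#C/C(C)=C/CO | starting material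
2 | (E)-3-methylpenta-2,4-dien-1-ol | C=C/C(C)=C/CO | intermediate
3 | (E)-3-methylpenta-2,4-dienal | C=C/C(C)=C/C=O | intermediate
4 | methyl propiolate | C#CC(=O)OC | starting material
5 | methyl (4R,5E)-4-hydroxy-6-methylocta-5,7-dien-2-ynoate | C=C/C(C)=C/[C@@H](O)C#CC(=O)OC | intermediate
6 | methyl (4R,5E)-6-methyl-4-(triethylsilyloxy)octa-5,7-dien-2-ynoate | C=C/C(C)=C/[C@@H](O[Si](CC)(CC)CC)C#CC(=O)OC | intermediate
7 | 4-methoxybenzyl alcohol | COc1ccc(CO)cc1 | starting material
8 | tributyl(iodomethyl)stannane | CCCC[Sn](CCCC)(CCCC)CI | starting material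
9 | tributyl[(4-methoxybenzyloxy)methyl]stannane | CCCC[Sn](CCCC)(CCCC)COCc1ccc(OC)cc1 | intermediate
10 | lithium bis[(4-methoxybenzyloxy)methyl]cuprate (not isolated) | [Li+].COc1ccc(COC[Cu-]COCc2ccc(OC)cc2)cc1 | intermediate
11 | lithium alkenyl(alkoxymethyl)cuprate, copper on C11, syn adduct of 10 to 6 (not isolated) | [Li+].C=C/C(C)=C/[C@@H](O[Si](CC)(CC)CC)/C(COCc1ccc(OC)cc1)=C(/[Cu-]COCc1ccc(OC)cc1)C(=O)OC | intermediate
12 | methyl (2Z,4R,5E)-3-[(4-methoxybenzyloxy)methyl]-6-methyl-2-[(4,4,5,5-tetramethyl-1,3,2-dioxaborolan-2-yl)methyl]-4-(triethylsilyloxy)octa-2,5,7-trienoate | C=C/C(C)=C/[C@@H](O[Si](CC)(CC)CC)/C(COCc1ccc(OC)cc1)=C(/CB1OC(C)(C)C(C)(C)O1)C(=O)OC | intermediate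
13 | methyl (2Z,4R,5E)-2-(hydroxymethyl)-3-[(4-methoxybenzyloxy)methyl]-6-methyl-4-(triethylsilyloxy)octa-2,5,7-trienoate (not isolated) | C=C/C(C)=C/[C@@H](O[Si](CC)(CC)CC)/C(COCc1ccc(OC)cc1)=C(/CO)C(=O)OC | intermediate
14 | (5R)-3-(hydroxymethyl)-4-[(4-methoxybenzyloxy)methyl]-5-[(1E)-2-methylbuta-1,3-dienyl]furan-2(5H)-one | C=C/C(C)=C/[C@H]1OC(=O)C(CO)=C1COCc1ccc(OC)cc1 | intermediate
15 | (5R)-4-[(4-methoxybenzyloxy)methyl]-5-[(1E)-2-methylbuta-1,3-dienyl]-3-[(triethylsilyloxy)methyl]furan-2(5H)-one | C=C/C(C)=C/[C@H]1OC(=O)C(CO[Si](CC)(CC)CC)=C1COCc1ccc(OC)cc1 | intermediate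
16 | (5R)-4-(hydroxymethyl)-5-[(1E)-2-methylbuta-1,3-dienyl]-3-[(triethylsilyloxy)methyl]furan-2(5H)-one | C=C/C(C)=C/[C@H]1OC(=O)C(CO[Si](CC)(CC)CC)=C1CO | intermediate
17 | (2R)-2-[(1E)-2-methylbuta-1,3-dienyl]-5-oxo-4-[(triethylsilyloxy)methyl]-2,5-dihydrofuran-3-carbaldehyde | C=C/C(C)=C/[C@H]1OC(=O)C(CO[Si](CC)(CC)CC)=C1C=O | intermediate
18 | 2,3-dibromopropene | BrCC(Br)=C | starting material
19 | (2-bromoallyl)tributylstannane | CCCC[Sn](CCCC)(CCCC)CC(Br)=C | intermediate
20 | (4S,5S)-2-(2-bromoallyl)-4,5-diphenyl-1,3-ditosyl-1,3,2-diazaborolidine (not isolated) | C=C(Br)CB1N(S(=O)(=O)c2ccc(C)cc2)[C@@H](c2ccccc2)[C@H](c2ccccc2)N1S(=O)(=O)c1ccc(C)cc1 | intermediate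
21 | (5R)-4-[(1S)-3-bromo-1-hydroxybut-3-enyl]-5-[(1E)-2-methylbuta-1,3-dienyl]-3-[(triethylsilyloxy)methyl]furan-2(5H)-one | C=C/C(C)=C/[C@H]1OC(=O)C(CO[Si](CC)(CC)CC)=C1[C@@H](O)CC(Br)=C | intermediate
22 | (5R)-4-[(1S)-3-bromo-1-(tert-butyldimethylsilyloxy)but-3-enyl]-5-[(1E)-2-methylbuta-1,3-dienyl]-3-[(triethylsilyloxy)methyl]furan-2(5H)-one (key-step precursor) | C=C/C(C)=C/[C@H]1OC(=O)C(CO[Si](CC)(CC)CC)=C1[C@@H](O[Si](C)(C)C(C)(C)C)CC(Br)=C | intermediate
23 | carbon monoxide | [C-]#[O+] | starting material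
24 | C2 B-alkyl-9-borabicyclo[3.3.1]nonane from 22 (not isolated) | C1CC2CCCC(C1)B2CC/C(C)=C/[C@H]1OC(=O)C(CO[Si](CC)(CC)CC)=C1[C@@H](O[Si](C)(C)C(C)(C)C)CC(Br)=C | intermediate
25 | (4E,6R,8S)-8-(tert-butyldimethylsilyloxy)-1-oxo-13-(triethylsilyloxy)germacra-4,7(11),10(14)-trien-12,6-olide (key-step product) | CC(C)(C)[Si](C)(C)O[C@H]1CC(=C)C(=O)CC/C(C)=C/[C@H]2OC(=O)C(CO[Si](CC)(CC)CC)=C12 | intermediate
26 | (4R,5R,6S,8S)-8-(tert-butyldimethylsilyloxy)-4,5-epoxy-1-oxo-13-(triethylsilyloxy)germacra-7(11),10(14)-dien-12,6-olide | CC(C)(C)[Si](C)(C)O[C@H]1CC(=C)C(=O)CC[C@@]2(C)O[C@@H]2[C@H]2OC(=O)C(CO[Si](CC)(CC)CC)=C12 | intermediate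
27 | (10R)-10-hydroperoxide of 28 (not isolated) | CC(C)(C)[Si](C)(C)O[C@H]1C[C@@](C)(OO)C(=O)CC[C@@]2(C)O[C@@H]2[C@H]2OC(=O)C(CO[Si](CC)(CC)CC)=C12 | intermediate
28 | (4R,5R,6S,8S,10R)-8-(tert-butyldimethylsilyloxy)-4,5-epoxy-10-hydroxy-1-oxo-13-(triethylsilyloxy)germacr-7(11)-en-12,6-olide | CC(C)(C)[Si](C)(C)O[C@H]1C[C@@](C)(O)C(=O)CC[C@@]2(C)O[C@@H]2[C@H]2OC(=O)C(CO[Si](CC)(CC)CC)=C12 | intermediate
29 | (4R,5R,6S,8S,10R)-8-(tert-butyldimethylsilyloxy)-4,5-epoxy-10,13-dihydroxy-1-oxogermacr-7(11)-en-12,6-olide | CC(C)(C)[Si](C)(C)O[C@H]1C[C@@](C)(O)C(=O)CC[C@@]2(C)O[C@@H]2[C@H]2OC(=O)C(CO)=C12 | intermediate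
30 | (4R,5R,6S,8S,10R)-10,13-diacetoxy-8-(tert-butyldimethylsilyloxy)-4,5-epoxy-1-oxogermacr-7(11)-en-12,6-olide | CC(C)(C)[Si](C)(C)O[C@H]1C[C@@](C)(OC(C)=O)C(=O)CC[C@@]2(C)O[C@@H]2[C@H]2OC(=O)C(COC(C)=O)=C12 | intermediate
31 | (4R,5R,6S,8S,10R)-10,13-diacetoxy-4,5-epoxy-8-hydroxy-1-oxogermacr-7(11)-en-12,6-olide | O[C@H]1C[C@@](C)(OC(C)=O)C(=O)CC[C@@]2(C)O[C@@H]2[C@H]2OC(=O)C(COC(C)=O)=C12 | intermediate
32 | tiglic acid | C/C=C(\C)C(=O)O | starting material
33 | (E)-2-methylbut-2-enoic 2,4,6-trichlorobenzoic anhydride (not isolated) | C/C=C(\C)C(=O)OC(=O)c1c(Cl)cc(Cl)cc1Cl | intermediate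
34 | CNP0175424.1 | C/C=C(\C)C(=O)O[C@H]1C[C@@](C)(OC(C)=O)C(=O)CC[C@@]2(C)O[C@@H]2[C@H]2OC(=O)C(COC(C)=O)=C12 | target

Total step count: 20. Longest linear sequence: 18 (steps 1–4, 6–10, 12–20).

Steps most likely to fail

Step 14 (labelled step).
- What may go wrong: intermolecular coupling may compete with ring closure. The borane may be lost by protodeboronation before it reaches the acylpalladium. Hydroboration may stray to the bromoalkene. The base may slowly remove the C6 proton and epimerise C6.
- Fallback, from 22 to 25: borane 24 is made as in step 14. It is subjected to the known hydride-induced carbonylation of B-alkyl-9-BBN reagents (CO 1 atm, KBH(OiPr)3, THF, 0 °C, then buffered H2O2), which still takes C1 from CO and gives the open-chain C1 aldehyde F1.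
- An intramolecular Nozaki–Hiyama–Kishi reaction of the alkenyl bromide with this aldehyde (CrCl2, NiCl2 cat., DMSO/THF, high dilution, base-free) closes ring A at C1–C10 as the cyclic C1 allylic alcohol F2. Dess–Martin oxidation then rejoins the route at 25.

Step 16.
- What may go wrong: facial selectivity may be poor when the planar C10 radical captures oxygen. The radical may also be reduced to the α-methyl ketone.
- Fallback, from 26 to 29: 1,4-hydrosilylation of the enone (Et3SiH, RhCl(PPh3)3, toluene, 23–50 °C) gives regiospecifically the tetrasubstituted C1(10) triethylsilyl enol ether F3.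
- Rubottom oxidation (mCPBA, NaHCO3, CH2Cl2, −20 °C) delivers oxygen to C10 in a polar, concerted step. After silyl migration it gives the 10-O-triethylsilyl ketone F4.
- PPTS in MeOH removes both triethylsilyl groups and the route is rejoined at 29.

Step 6.
- What may go wrong: transfer of the α-alkoxymethyl ligand may be sluggish. The alkene geometry may be lost through allenolate equilibration of the alkenylcopper during the slow alkylation above −78 °C.
- Fallback, from 6 to 13: cuprate 10 is added as before, but the alkenylcopper is quenched at −78 °C with I2 (1 equiv), a trap fast enough to preserve geometry, giving the α-iodo enoate F5.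
- A Stille coupling with (tributylstannyl)methanol (Pd2(dba)3, AsPh3, NMP, 40 °C) then forms C11–C13 with retention. The route is rejoined at 13, which is taken through the acid stage of step 7.

Further compounds
F1 | step 14 | (4E)-5-{(2R)-3-[(1S)-3-bromo-1-(tert-butyldimethylsilyloxy)but-3-enyl]-5-oxo-4-[(triethylsilyloxy)methyl]-2,5-dihydrofuran-2-yl}-4-methylpent-4-enal | O=CCC/C(C)=C/[C@H]1OC(=O)C(CO[Si](CC)(CC)CC)=C1[C@@H](O[Si](C)(C)C(C)(C)C)CC(Br)=C
F2 | step 14 | (4E,6R,8S)-8-(tert-butyldimethylsilyloxy)-1-hydroxy-13-(triethylsilyloxy)germacra-4,7(11),10(14)-trien-12,6-olide (C1 epimers) | CC(C)(C)[Si](C)(C)O[C@H]1CC(=C)C(O)CC/C(C)=C/[C@H]2OC(=O)C(CO[Si](CC)(CC)CC)=C12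
F3 | step 16 | (4R,5R,6S,8S)-8-(tert-butyldimethylsilyloxy)-4,5-epoxy-1,13-bis(triethylsilyloxy)germacra-1(10),7(11)-dien-12,6-olide | CC(C)(C)[Si](C)(C)O[C@H]1CC(C)=C(O[Si](CC)(CC)CC)CC[C@@]2(C)O[C@@H]2[C@H]2OC(=O)C(CO[Si](CC)(CC)CC)=C12
F4 | step 16 | (4R,5R,6S,8S,10R)-8-(tert-butyldimethylsilyloxy)-4,5-epoxy-1-oxo-10,13-bis(triethylsilyloxy)germacr-7(11)-en-12,6-olide | CC(C)(C)[Si](C)(C)O[C@H]1C[C@@](C)(O[Si](CC)(CC)CC)C(=O)CC[C@@]2(C)O[C@@H]2[C@H]2OC(=O)C(CO[Si](CC)(CC)CC)=C12
F5 | step 6 | methyl (2E,4R,5E)-2-iodo-3-[(4-methoxybenzyloxy)methyl]-6-methyl-4-(triethylsilyloxy)octa-2,5,7-trienoate | C=C/C(C)=C/[C@@H](O[Si](CC)(CC)CC)/C(COCc1ccc(OC)cc1)=C(/I)C(=O)OC
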